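## The problem

The target is a single cyclohexene ring, numbered here C1(OBz)–C2=C3–C4(OBz)–C5(OH)–C6(OH)(C7H2OH). The only carbon outside the ring is C7, on the quaternary carbinol C6, so the task is to place four ring oxygens and one hydroxymethyl group with the right configuration. The four contiguous stereocentres C4, C5, C6 and C1 carry the two benzoates on one face and the C5 and C6 hydroxyls on the other. C5 is the centre that can control its neighbours: a free hydroxyl there can deliver an oxidant to its own face of a C6=C1 double bond, which fixes C6, and C1 then follows from an anti opening of the oxirane. C4 lies outside this relay, and if C4 and C5 come from a cis-diol, C4 needs an inversion of its own. The benzoates are the fragile groups of the target: under base the C1 ester can move to the primary C7 hydroxyl and the C4 ester to C5, and both are allylic. Two intermediates are fragile as well: a cyclohexa-1,3-diene carrying the C4 and C5 oxygens becomes a phenol once one of its C–O bonds is turned into a leaving group, and a vinyl oxirane is opened or rearranged by strong Lewis acids. The feature that makes the key step possible is the secondary C5 hydroxyl next to C6: in a C6=C1–C2=C3 diene it is allylic only to the trisubstituted C6=C1 bond. The target's pattern (C6–OH cis to C5–OH, C1 benzoate trans to C6–OH) is what remains when a C6–C1 oxirane formed syn to C5–OH is opened at C1 by benzoate.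

## Retrosynthesis

**Si–O at C7.** Target 11 is traced back to its C7 silyl ether 10. The primary hydroxyl must stay masked until both benzoates are in place, because a free primary alcohol would be esterified first in any acylation or Mitsunobu step. The forward reaction must be non-basic so that no benzoate migrates to C7.

**C4–O, with inversion.** Compound 10 is cut at the C4 benzoate to triol 9 and benzoic acid 7 (Mitsunobu reaction). The alternative would be to install this benzoate on the diene, before the epoxidation. That requires SN2 displacement at a dienylic carbinol of a cyclohexadiene cis-diol, where activation invites loss of water to a phenol and a free 1,2-diol gives no assurance which oxygen is activated. In 9 the ring has one alkene and a quaternary C6, so it cannot aromatise, and C4 is the only carbinol carbon open to backside attack. The price is that C4 passes through the key step as its native cis oxygen under a silyl group. Triol 9 comes from 8 by removing that one silyl ether, which requires two silyl groups of different stability on C4 and C7.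

**C1–O.** Compound 8 is cut at the C1 benzoate to vinyl epoxide 6 and 7. Opening the oxirane at C1 with inversion gives the C1 ester and the C6 tertiary hydroxyl in one step. The forward reaction must choose C1 over C6 and over conjugate attack at C3; the C5 hydroxyl, syn to the oxirane, is the handle for this.

**C6–O and C1–O of the oxirane (key disconnection).** Epoxide 6 is cut back to dienol 5. This removes two stereocentres and the quaternary carbinol at once and leaves a diene whose only stereocentres are C4 and C5. The forward reaction must put oxygen on the C5–OH face of C6=C1 and leave C2=C3 alone.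

**Si–O at C7, C6–C7, Si–O at C4.** Dienol 5 comes from diol 4 by silylation of the primary hydroxyl. Compound 4 comes from vinyl bromide 2 and (tributylstannyl)methanol 3 by Stille coupling, which forms the only new C–C bond. Compound 2 comes from the commercial cis-dihydrodiol 1 by silylation of the hydroxyl remote from bromine. Silylating first gives a lipophilic, stable coupling partner and avoids acetonide formation and removal. Diol 1 supplies C5 in its final configuration and C4 as the epimer to be inverted later.

## Roads not taken

**Alternative 1:** The cut is C6–C1, made by an Ireland–Claisen ring contraction. The sugar lactone A1 (D-gluco configuration, with an (E)-2-alkoxyvinyl group on the ring-oxygen carbon) would be converted to its silyl ketene acetal. A [3,3] shift would then form C6–C1 and C2=C3 as the ring C–O bond breaks, giving acid A2.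
- Merits: C4 and C5 come from the sugar already trans, so no inversion is needed. This is better than the chosen plan, which needs a Mitsunobu step at C4. The carbocycle, the quaternary C6 and C1 arise in one C–C bond formation, and the starting sugar is cheaper than an enzymatic diol.
- Weak points: the enolate of A1 has a benzyloxy group on the adjacent carbon and can eliminate. The configurations at C1 and C6 depend on a boat-like transition state and on a pure (E)-enol ether that takes several steps to make. A2 must then be reduced at the carboxyl group, two 4-methoxybenzyl ethers exchanged for benzoates, and a secondary and a tertiary benzyl ether removed without touching C2=C3 or the esters.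
- Comparison: this would take well over twelve steps. The chosen plan sets against its one inversion a length of eight steps and no ether cleavage at the end.

**Alternative 2:** The cut is C5–C6, made by a pinacol cyclisation. SmI2 would couple the C5 aldehyde and the C6 ketone of the (Z)-keto-aldehyde A3 to give the cis-diol A4.
- Merits: the C5/C6 diol is delivered free and cis in the ring-forming step. In such closures the new hydroxyls usually end up trans to neighbouring alkoxy groups, which is the target's pattern, so for the C4/C5 and C6/C1 relationships this road is as good as the chosen one.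
- Weak points: both carbonyls of A3 carry an oxygen on the adjacent carbon, and SmI2 cleaves such C–O bonds readily. The (Z)-alkene between two stereocentres must be made and kept, since the (E)-isomer cannot close. The aldehyde is epimerisable at C4. The 4-methoxybenzyl ethers of A4 must later be exchanged for benzoates next to a free diol.
- Comparison: A3 needs a long acyclic synthesis and the end game needs extra protection. The chosen plan buys the ring ready-made and forms only one C–C bond.

**Alternative 3:** The cut is C6–C7, made by a silicon tether. SmI2 would reduce the C–Br bond of the (bromomethyl)dimethylsilyl ether on the C1 oxygen of ketone A5, and the organosamarium would add to the C6 carbonyl to give oxasilolane A6. Tamao oxidation would then release C7–OH and C1–OH.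
- Merits: the five-membered ring forces C7 onto the face of the C1 oxygen, so the C6 configuration is as secure as with hydroxyl delivery, and the C4 benzoate is already present.
- Weak points: A5 is a ketone with oxygen on both adjacent carbons, a C2=C3 bond that can move into conjugation, and a benzoate that can then be eliminated to give a phenol. SmI2 can cleave the C1–O or C5–O bond instead of the C–Br bond. The basic peroxide of the Tamao step endangers the benzoate. Afterwards the secondary C1–OH must be benzoylated beside the primary C7–OH, which needs further protection.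
- Comparison: the chosen plan carries C7 in from the start through a cross-coupling on a stable vinyl bromide and never passes through a ketone at C6. It sets against the tether's certainty a delivery step that depends on vanadium binding to one hydroxyl.

Key step: step 4

Assumption: the commercial cis-dihydrodiol of bromobenzene is the (1S,2S) enantiomer formed by toluene dioxygenase, and the ring locants C1 to C7 of the target are used for every intermediate.

## Route

Step 1
Reactants: 1 (1S,2S)-3-bromocyclohexa-3,5-diene-1,2-diol
Product: 2 (1S,6S)-2-bromo-6-[(tert-butyldimethylsilyl)oxy]cyclohexa-2,4-dien-1-ol (silyl ether on the later C4 oxygen; the later C5 hydroxyl, next to C–Br, is free)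
Conditions: TBSCl (1.05 equiv), imidazole (2.2 equiv), DMF, −20 °C to 0 °C
Reagents that add atoms: tert-butyldimethylsilyl chloride, CC(C)(C)[Si](C)(C)Cl
Why: Regioselective monosilylation of a cis-1,2-diol: the hydroxyl next to the brominated sp2 carbon is the more hindered and less nucleophilic one, so a bulky silyl chloride at low temperature should take the remote hydroxyl, a preference documented for 3-halo cis-1,2-diols of this family; no stereocentre is touched.

Step 2
Reactants: 2 (1S,6S)-2-bromo-6-[(tert-butyldimethylsilyl)oxy]cyclohexa-2,4-dien-1-ol; 3 (tributylstannyl)methanol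
Product: 4 (1R,6S)-6-[(tert-butyldimethylsilyl)oxy]-2-(hydroxymethyl)cyclohexa-2,4-dien-1-ol
Conditions: Pd(PPh3)4 (5 mol %), CuI (10 mol %), 1,4-dioxane (degassed), 70 °C
Reagents that add atoms: none
Why: Stille coupling: Pd(PPh3)4 inserts into the C6–Br bond and the stannane transfers its hydroxymethyl group in preference to butyl, forming C6–C7 without moving the alkene; the free secondary hydroxyl and the silyl ether are inert to zerovalent palladium, and CuI allows a temperature low enough to limit Diels–Alder dimerisation of the diene.

Step 3
Reactants: 4 (1R,6S)-6-[(tert-butyldimethylsilyl)oxy]-2-(hydroxymethyl)cyclohexa-2,4-dien-1-ol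
Product: 5 (1R,6S)-6-[(tert-butyldimethylsilyl)oxy]-2-{[(tert-butyldiphenylsilyl)oxy]methyl}cyclohexa-2,4-dien-1-ol (diene with free C5 hydroxyl, C4–OTBS cis to it, C7–OTBDPS)
Conditions: TBDPSCl (1.1 equiv), imidazole, CH2Cl2, 0 °C
Reagents that add atoms: tert-butyldiphenylsilyl chloride, CC(C)(C)[Si](Cl)(c1ccccc1)c1ccccc1
Why: Silyl ether formation: the primary allylic C7 hydroxyl reacts far faster with the bulky chloride than the secondary C5 hydroxyl flanked by C4–OTBS and the substituted C6, so C5–OH stays free to direct the next step; the more robust silyl group goes on C7 because it must outlast the later acid cleavage of the C4 TBS ether.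

Step 4
Reactants: 5 (1R,6S)-6-[(tert-butyldimethylsilyl)oxy]-2-{[(tert-butyldiphenylsilyl)oxy]methyl}cyclohexa-2,4-dien-1-ol
Product: 6 (1S,2S,3S,6R)-3-[(tert-butyldimethylsilyl)oxy]-1-{[(tert-butyldiphenylsilyl)oxy]methyl}-7-oxabicyclo[4.1.0]hept-4-en-2-ol (C6–C1 oxirane, C5–OH and C4–OTBS all on one face; C2=C3 intact)
Conditions: VO(acac)2 (5 mol %), t-BuOOH (5.5 M in decane, 1.5 equiv), CH2Cl2, 0 °C to rt
Reagents that add atoms: tert-butyl hydroperoxide, CC(C)(C)OO
Why: Hydroxyl-directed epoxidation of a cyclic allylic alcohol, the closest known reaction type being the syn epoxidation of cyclohex-2-en-1-ols with VO(acac)2 and tert-butyl hydroperoxide. The C5 alkoxide and the alkylperoxide bind to pentavalent vanadium, and the metal-bound peroxide oxygen is passed to the C6=C1 bond within this complex. The oxirane closes by concerted transfer of one oxygen atom to both alkene carbons (a [2+1] addition forming C6–O and C1–O together), so it is necessarily cis-fused and no exo or endo choice arises. C6 and C1 are both set by the existing C5 centre: oxygen arrives on the face that carries C5–OH, which places the C6 oxygen cis to the C5 hydroxyl and C7 on the opposite face. Face selectivity comes from this tether, helped by A1,2 strain with the C6 substituent, which holds C5–OH pseudoaxial, the geometry that reacts fastest. Site selectivity comes from C6=C1 being the only alkene allylic to a free hydroxyl and the more electron-rich, trisubstituted one; C2=C3 is only homoallylic and the silyl ethers on C4 and C7 cannot bind the metal. The C4 silyl ether is on the same face but pseudoequatorial and remote from C6=C1, so it should not block delivery. Low temperature, a short reaction time and a mildly basic work-up are chosen because the vinyl oxirane is sensitive to Lewis acid.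

Step 5
Reactants: 6 (1S,2S,3S,6R)-3-[(tert-butyldimethylsilyl)oxy]-1-{[(tert-butyldiphenylsilyl)oxy]methyl}-7-oxabicyclo[4.1.0]hept-4-en-2-ol; 7 benzoic acid
Product: 8 (1S,4S,5S,6S)-4-[(tert-butyldimethylsilyl)oxy]-6-{[(tert-butyldiphenylsilyl)oxy]methyl}-5,6-dihydroxycyclohex-2-en-1-yl benzoate
Conditions: PhCO2H (1.5 equiv), Ti(OiPr)4 (1.5 equiv), CH2Cl2, 0 °C to rt; aqueous tartaric acid work-up
Reagents that add atoms: none
Why: Ti(OiPr)4-mediated opening of a 2,3-epoxy alcohol by a carboxylic acid: the titanium alkoxide of C5–OH holds the syn oxirane oxygen and benzoate attacks the carbon remote from the carbinol, C1, which is also the allylic and less substituted oxirane carbon; attack is anti to the C1–O bond, so C1 is inverted (benzoate opposite to the C5 and C6 oxygens) and C6 keeps its oxygen as the tertiary hydroxyl.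

Step 6
Reactants: 8 (1S,4S,5S,6S)-4-[(tert-butyldimethylsilyl)oxy]-6-{[(tert-butyldiphenylsilyl)oxy]methyl}-5,6-dihydroxycyclohex-2-en-1-yl benzoate
Product: 9 (1S,4S,5S,6S)-6-{[(tert-butyldiphenylsilyl)oxy]methyl}-4,5,6-trihydroxycyclohex-2-en-1-yl benzoate
Conditions: camphorsulfonic acid (0.2 equiv), MeOH–CH2Cl2 (1:1), 0 °C to rt
Reagents that add atoms: none
Why: Acid-catalysed methanolysis of a silyl ether: a secondary TBS ether is cleaved under conditions that a primary TBDPS ether and benzoate esters survive, which frees the C4 hydroxyl alone; no stereocentre changes.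

Step 7
Reactants: 9 (1S,4S,5S,6S)-6-{[(tert-butyldiphenylsilyl)oxy]methyl}-4,5,6-trihydroxycyclohex-2-en-1-yl benzoate; 7 benzoic acid
Product: 10 (1S,4R,5S,6S)-6-{[(tert-butyldiphenylsilyl)oxy]methyl}-5,6-dihydroxycyclohex-2-ene-1,4-diyl dibenzoate
Conditions: PPh3 (2 equiv), DIAD (2 equiv), PhCO2H (2 equiv), THF, 0 °C to rt
Reagents that add atoms: none
Why: Mitsunobu reaction: of the three hydroxyls only the allylic C4–OH sits on a carbon open to SN2 attack (C5 is flanked by the quaternary C6, and C6 is tertiary), and because all three are cis no oxirane can form, so benzoate should displace the C4 oxyphosphonium with inversion and place the C4 ester trans to C5–OH; the ring now has one alkene and a quaternary C6, so the loss of water to an arene that threatens a dienylic alcohol is impossible.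

Step 8
Reactants: 10 (1S,4R,5S,6S)-6-{[(tert-butyldiphenylsilyl)oxy]methyl}-5,6-dihydroxycyclohex-2-ene-1,4-diyl dibenzoate
Product: 11 (1S,4R,5S,6S)-5,6-dihydroxy-6-(hydroxymethyl)cyclohex-2-ene-1,4-diyl dibenzoate (CNP0212417.1)
Conditions: HF·pyridine, pyridine, THF, 0 °C to rt (polypropylene vessel)
Reagents that add atoms: none
Why: Fluoride cleavage of a silyl ether: HF·pyridine removes the primary TBDPS group under mildly acidic conditions, under which the base-promoted migration of the C1 benzoate to the new primary hydroxyl and of the C4 benzoate to C5 should not occur; all four stereocentres are untouched.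

## Compound list

1 | (1S,2S)-3-bromocyclohexa-3,5-diene-1,2-diol | O[C@H]1C=CC=C(Br)[C@H]1O | starting material
2 | (1S,6S)-2-bromo-6-[(tert-butyldimethylsilyl)oxy]cyclohexa-2,4-dien-1-ol | C1=C[C@H](O[Si](C)(C)C(C)(C)C)[C@H](O)C(Br)=C1 | intermediate
3 | (tributylstannyl)methanol | OC[Sn](CCCC)(CCCC)CCCC | starting material
4 | (1R,6S)-6-[(tert-butyldimethylsilyl)oxy]-2-(hydroxymethyl)cyclohexa-2,4-dien-1-ol | C1=C[C@H](O[Si](C)(C)C(C)(C)C)[C@H](O)C(CO)=C1 | intermediate
5 | (1R,6S)-6-[(tert-butyldimethylsilyl)oxy]-2-{[(tert-butyldiphenylsilyl)oxy]methyl}cyclohexa-2,4-dien-1-ol | C1=C[C@H](O[Si](C)(C)C(C)(C)C)[C@H](O)C(CO[Si](c2ccccc2)(c2ccccc2)C(C)(C)C)=C1 | intermediate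
6 | (1S,2S,3S,6R)-3-[(tert-butyldimethylsilyl)oxy]-1-{[(tert-butyldiphenylsilyl)oxy]methyl}-7-oxabicyclo[4.1.0]hept-4-en-2-ol | C1=C[C@H](O[Si](C)(C)C(C)(C)C)[C@H](O)[C@]2(CO[Si](c3ccccc3)(c3ccccc3)C(C)(C)C)O[C@H]12 | intermediate
7 | benzoic acid | OC(=O)c1ccccc1 | starting material
8 | (1S,4S,5S,6S)-4-[(tert-butyldimethylsilyl)oxy]-6-{[(tert-butyldiphenylsilyl)oxy]methyl}-5,6-dihydroxycyclohex-2-en-1-yl benzoate | O=C(O[C@H]1C=C[C@H](O[Si](C)(C)C(C)(C)C)[C@H](O)[C@@]1(O)CO[Si](c2ccccc2)(c2ccccc2)C(C)(C)C)c1ccccc1 | intermediate
9 | (1S,4S,5S,6S)-6-{[(tert-butyldiphenylsilyl)oxy]methyl}-4,5,6-trihydroxycyclohex-2-en-1-yl benzoate | O=C(O[C@H]1C=C[C@H](O)[C@H](O)[C@@]1(O)CO[Si](c2ccccc2)(c2ccccc2)C(C)(C)C)c1ccccc1 | intermediate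
10 | (1S,4R,5S,6S)-6-{[(tert-butyldiphenylsilyl)oxy]methyl}-5,6-dihydroxycyclohex-2-ene-1,4-diyl dibenzoate | O=C(O[C@H]1C=C[C@@H](OC(=O)c2ccccc2)[C@H](O)[C@@]1(O)CO[Si](c3ccccc3)(c3ccccc3)C(C)(C)C)c1ccccc1 | intermediate
11 | (1S,4R,5S,6S)-5,6-dihydroxy-6-(hydroxymethyl)cyclohex-2-ene-1,4-diyl dibenzoate | O=C(O[C@H]1C=C[C@@H](OC(=O)c2ccccc2)[C@H](O)[C@@]1(O)CO)c1ccccc1 | target

## Step count and least certain steps

Total: 8 steps. Longest linear sequence: 8 steps, from 1 (the route is linear; 3 and 7 are bought).

**Step 4 (key step).** The vinyl oxirane may be opened or rearranged by the Lewis-acidic vanadium species as it forms. The C5 carbinol may be oxidised instead of directing. If the hindered hydroxyl binds poorly, slow undirected oxidation would erode face and site selectivity. Fallback: reagent-controlled epoxidation through the primary hydroxyl, setting out from 4.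
- Katsuki–Sharpless asymmetric epoxidation of 4 (Ti(OiPr)4, diethyl tartrate, t-BuOOH, 4 Å molecular sieves, CH2Cl2, −20 °C) should give the epoxy diol (1S,2S,3S,6R)-3-[(tert-butyldimethylsilyl)oxy]-1-(hydroxymethyl)-7-oxabicyclo[4.1.0]hept-4-en-2-ol F1.
- The tartrate must send oxygen to the C5–OH face. By analogy with (E)-hex-2-en-1-ol, where L-(+)-diethyl tartrate gives the (2S,3S) epoxide, this should be D-(−)-diethyl tartrate.
- Silylation of the primary hydroxyl (TBDPSCl, imidazole, CH2Cl2, 0 °C) returns to the route at 6.

**Step 1.** Silylation may be spread over both hydroxyls, with bis-silylation or silyl migration between the cis oxygens. Fallback: differentiate the hydroxyls after the carbon substituent is in place, setting out from 1.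
- Stille coupling of 1 with 3 (Pd(PPh3)4, CuI, dioxane, 70 °C) gives the triol (1S,2R)-3-(hydroxymethyl)cyclohexa-3,5-diene-1,2-diol F2.
- TBDPSCl and imidazole at 0 °C take the primary hydroxyl to give (1S,2R)-3-{[(tert-butyldiphenylsilyl)oxy]methyl}cyclohexa-3,5-diene-1,2-diol F3.
- TBSCl and imidazole at −20 °C then silylate the C4 hydroxyl, now next to a C5 hydroxyl shielded by the bulky C6 substituent, and the sequence returns at 5.

**Step 2.** Oxidative addition may be slow at a temperature the diene tolerates, so Diels–Alder dimerisation, butyl transfer or protodestannylation could take over. Fallback: carbonylation and reduction, setting out from 2.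
- Methoxycarbonylation of 2 (Pd(OAc)2, PPh3, CO at 1 atm, MeOH, Et3N, DMF, 50 °C) gives methyl (5S,6R)-5-[(tert-butyldimethylsilyl)oxy]-6-hydroxycyclohexa-1,3-diene-1-carboxylate F4.
- Reduction with i-Bu2AlH (CH2Cl2, −78 °C) returns to the route at 4.

**Step 5.** Benzoate may attack C3 with allylic shift, isopropoxide may compete as nucleophile, or the acyl group may migrate on titanium. Fallback: separate the opening from the acylation, setting out from 6.
- Hydrolytic opening of 6 (dilute aqueous H2SO4 in THF, 0 °C) gives (1S,2R,3S,4S)-4-[(tert-butyldimethylsilyl)oxy]-2-{[(tert-butyldiphenylsilyl)oxy]methyl}cyclohex-5-ene-1,2,3-triol F5.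
- Benzoylation of its least hindered secondary hydroxyl, the allylic C1–OH (benzoyl chloride, pyridine, CH2Cl2, −40 °C), returns to the route at 8.

**Step 7.** The reagent may be tied up as cyclic phosphoranes of the cis hydroxyls, or benzoate may be delivered to C2 with allylic shift. Fallback: make C4–OH the only free hydroxyl, setting out from 8.
- 2,2-Dimethoxypropane and pyridinium p-toluenesulfonate in CH2Cl2 give the acetonide of 8 across the C5 and C6 hydroxyls F6.
- HF·pyridine buffered with pyridine (THF, 0 °C to rt) removes the secondary TBS ether to give the C4 alcohol of that acetonide F7.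
- The Mitsunobu reaction (PPh3, DIAD, 7, THF) gives the C4-inverted dibenzoate acetonide F8.
- 80% aqueous acetic acid at 40 °C removes the acetonide and returns to the route at 10.

## Further compounds

F1 | step 4 | (1S,2S,3S,6R)-3-[(tert-butyldimethylsilyl)oxy]-1-(hydroxymethyl)-7-oxabicyclo[4.1.0]hept-4-en-2-ol | C1=C[C@H](O[Si](C)(C)C(C)(C)C)[C@H](O)[C@]2(CO)O[C@H]12
F2 | step 1 | (1S,2R)-3-(hydroxymethyl)cyclohexa-3,5-diene-1,2-diol | C1=C[C@H](O)[C@H](O)C(CO)=C1
F3 | step 1 | (1S,2R)-3-{[(tert-butyldiphenylsilyl)oxy]methyl}cyclohexa-3,5-diene-1,2-diol | C1=C[C@H](O)[C@H](O)C(CO[Si](c2ccccc2)(c2ccccc2)C(C)(C)C)=C1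
F4 | step 2 | methyl (5S,6R)-5-[(tert-butyldimethylsilyl)oxy]-6-hydroxycyclohexa-1,3-diene-1-carboxylate | C1=C[C@H](O[Si](C)(C)C(C)(C)C)[C@H](O)C(C(=O)OC)=C1
F5 | step 5 | (1S,2R,3S,4S)-4-[(tert-butyldimethylsilyl)oxy]-2-{[(tert-butyldiphenylsilyl)oxy]methyl}cyclohex-5-ene-1,2,3-triol | O[C@H]1C=C[C@H](O[Si](C)(C)C(C)(C)C)[C@H](O)[C@@]1(O)CO[Si](c2ccccc2)(c2ccccc2)C(C)(C)C
F6 | step 7 | acetonide of 8 across the C5 and C6 hydroxyls (C1 benzoate, C4 TBS ether, C7 TBDPS ether) | O=C(O[C@H]1C=C[C@H](O[Si](C)(C)C(C)(C)C)[C@@H]2OC(C)(C)O[C@]12CO[Si](c3ccccc3)(c3ccccc3)C(C)(C)C)c1ccccc1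
F7 | step 7 | C4 alcohol of the C5,C6 acetonide (C1 benzoate, C7 TBDPS ether) | O=C(O[C@H]1C=C[C@H](O)[C@@H]2OC(C)(C)O[C@]12CO[Si](c3ccccc3)(c3ccccc3)C(C)(C)C)c1ccccc1
F8 | step 7 | C1,C4 dibenzoate of the C5,C6 acetonide, C4 inverted (C7 TBDPS ether) | O=C(O[C@H]1C=C[C@@H](OC(=O)c2ccccc2)[C@@H]3OC(C)(C)O[C@]13CO[Si](c4ccccc4)(c4ccccc4)C(C)(C)C)c1ccccc1
A1 | alternative 1 | D-gluco δ-lactone with benzyl ethers on the two carbons next to the carbonyl, a 4-methoxybenzyl ether on the following carbon and an (E)-2-[(4-methoxybenzyl)oxy]vinyl group on the ring-oxygen carbon | O=C1[C@H](OCc2ccccc2)[C@@H](OCc2ccccc2)[C@H](OCc2ccc(OC)cc2)[C@@H](/C=C/OCc2ccc(OC)cc2)O1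
A2 | alternative 1 | 1,6-bis(benzyloxy)-2,5-bis[(4-methoxybenzyl)oxy]cyclohex-3-ene-1-carboxylic acid with the target configuration | COc1ccc(cc1)CO[C@H]2C=C[C@@H](OCc3ccc(OC)cc3)[C@H](OCc4ccccc4)[C@@]2(OCc5ccccc5)C(=O)O
A3 | alternative 2 | (Z)-7-[(tert-butyldimethylsilyl)oxy]-2,5-bis[(4-methoxybenzyl)oxy]-6-oxohept-3-enal | O=C[C@H](OCc1ccc(OC)cc1)/C=C\[C@H](OCc1ccc(OC)cc1)C(=O)CO[Si](C)(C)C(C)(C)C
A4 | alternative 2 | 1-{[(tert-butyldimethylsilyl)oxy]methyl}-3,6-bis[(4-methoxybenzyl)oxy]cyclohex-4-ene-1,2-diol with the target configuration | COc1ccc(CO[C@H]2C=C[C@@H](OCc3ccc(OC)cc3)[C@H](O)[C@@]2(O)CO[Si](C)(C)C(C)(C)C)cc1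
A5 | alternative 3 | 4-{[(bromomethyl)dimethylsilyl]oxy}-6-[(tert-butyldimethylsilyl)oxy]-5-oxocyclohex-2-en-1-yl benzoate | BrC[Si](C)(C)O[C@H]1C=C[C@@H](OC(=O)c2ccccc2)[C@H](O[Si](C)(C)C(C)(C)C)C1=O
A6 | alternative 3 | cis-fused 2,2-dimethyl-1,2-oxasilolane tertiary alcohol carrying the C4 benzoate and the C5 TBS ether | C[Si]1(C)O[C@H]2C=C[C@@H](OC(=O)c3ccccc3)[C@H](O[Si](C)(C)C(C)(C)C)[C@@]2(O)C1
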